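Ring C of the flavanone is a pyran fused to ring A in which C4 is the benzylic carbon and O1 the phenolic oxygen, the two ends of an ortho-quinone methide, while C2–C3 with ring B is a styrene. Disconnecting C3–C4 and O1–C2 therefore leads to a fully substituted salicylaldehyde and 4-methoxystyrene. One enantioselective hetero-Diels–Alder reaction of the orthoformate-derived 4-methoxy methide, mediated by a chiral phosphoric acid, builds ring C, sets C2 and delivers C4 at the alcohol oxidation level. The precursor is 2-hydroxy-3,5-diprenyl-4-(triisopropylsilyloxy)benzaldehyde, with a free ortho-hydroxyl and a silyl ether that can later be removed without base.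

Key step: step 4

Remarks and assumptions
- Flavonoid numbering is used (O1, C2, C3, C4, C4a, C5–C8, C8a); ring A is the benzo ring, ring C the pyran ring, ring B the 4-methoxyphenyl group.
- The target, compound 15, is the natural 7-hydroxy-4'-methoxy-6,8-diprenylflavanone with 2S configuration.
- The 2,4-cis cycloadduct with 2S configuration is the (2S,4S) isomer; the priorities at C2 (O1 > C1' > C3 > H) do not change in steps 5–7, so 2S in 12 corresponds to 2S in 15.
- TRIP is 3,3'-bis(2,4,6-triisopropylphenyl)-1,1'-binaphthyl-2,2'-diyl hydrogen phosphate. Its sense of induction cannot be predicted with confidence; the enantiomer of the acid that leads to the drawn configuration would be assigned by a test reaction.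
- The C7 oxygen is carried as a triisopropylsilyl ether. This blocks para-quinone methide formation and cyclisation of that phenol onto its two prenyl neighbours, withstands the acid of steps 4 and 5, and comes off with buffered fluoride.
- Compound 13 is carried as a mixture of C4 epimers (C4 left open in its SMILES), since C4 becomes a carbonyl in step 6.

Step 1
Reactants: 1 β-resorcylaldehyde (2,4-dihydroxybenzaldehyde)
Product: 3 diiodide (2,4-dihydroxy-3,5-diiodobenzaldehyde), via monoiodide 2 (not isolated)
Conditions: NIS (2.2 equiv), CF3CO2H (10 mol %), MeCN, 0 °C to rt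
Reagents that add atoms: N-iodosuccinimide, O=C1CCC(=O)N1I
Why: Electrophilic aromatic iodination, in which C3 and C5 are each ortho or para to both hydroxyl groups whereas C6 is meta to both and next to the formyl group, so two equivalents of iodonium should stop at the 3,5-diiodide (the first iodine is expected at the less hindered C5, and any 3-iodo isomer converges on the same product).

Step 2
Reactants: 3 diiodide (2,4-dihydroxy-3,5-diiodobenzaldehyde)
Product: 4 silyl ether (2-hydroxy-3,5-diiodo-4-(triisopropylsilyloxy)benzaldehyde)
Conditions: TIPSOTf (1.1 equiv), 2,6-lutidine (2 equiv), CH2Cl2, −40 to 0 °C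
Reagents that add atoms: triisopropylsilyl trifluoromethanesulfonate, CC(C)[Si](OS(=O)(=O)C(F)(F)F)(C(C)C)C(C)C
Why: Selective O-silylation of a phenol, in which the 2-hydroxyl is tied into a hydrogen bond with the formyl group and is the less acidic one, so the more acidic 4-hydroxyl should be silylated, the very reactive silyl triflate overcoming the two flanking iodine atoms.

Step 3
Reactants: 4 silyl ether (2-hydroxy-3,5-diiodo-4-(triisopropylsilyloxy)benzaldehyde); 5 prenylstannane (tributyl(3-methylbut-2-enyl)stannane)
Product: 7 salicylaldehyde (2-hydroxy-3,5-bis(3-methylbut-2-enyl)-4-(triisopropylsilyloxy)benzaldehyde), via monoprenyl iodide 6 (not isolated)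
Conditions: 5 (3 equiv), Pd(PPh3)4 (10 mol %), DMF, 90 °C
Reagents that add atoms: tributyl(3-methylbut-2-enyl)stannane 5, CC(C)=CC[Sn](CCCC)(CCCC)CCCC
Why: Twofold Stille cross-coupling, in which zerovalent palladium inserts into each C–I bond, the prenyl group is transferred from tin and reductive elimination under triphenylphosphine ligation should give the linear prenyl arene, with the aldehyde, the hydrogen-bonded phenol and the silyl ether tolerated and the less hindered C5 iodide expected to react first.

Step 4
Reactants: 7 salicylaldehyde (2-hydroxy-3,5-bis(3-methylbut-2-enyl)-4-(triisopropylsilyloxy)benzaldehyde); 8 trimethyl orthoformate; 9 para-methoxystyrene (1-ethenyl-4-methoxybenzene)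
Product: 12 cycloadduct ((2S,4S)-4-methoxy-2-(4-methoxyphenyl)-6,8-bis(3-methylbut-2-enyl)-7-(triisopropylsilyloxy)chromane), via dimethyl acetal 10 (not isolated), via methoxy ortho-quinone methide 11 (not isolated)
Conditions: 8 (3 equiv), 9 (3 equiv), TRIP (10 mol %, whichever enantiomer leads to the (2S,4S) series), 5 Å MS, toluene, −20 °C to rt
Reagents that add atoms: trimethyl orthoformate 8, COC(OC)OC; 4-methoxystyrene 9, C=Cc1ccc(OC)cc1
Why: Proposed new method: acid-catalysed exchange with 8 gives acetal 10, which loses methanol with help from the free ortho-hydroxyl to give methide 11, present as its O-protonated form (a 2-hydroxyaryl methoxycarbenium ion) hydrogen-bonded and ion-paired to the chiral phosphate; the CH2 terminus of 9 adds to the methide carbon (C3–C4) and the phenolic oxygen closes on the incipient 4-methoxybenzylic cation (O1–C2) in an asynchronous inverse-electron-demand hetero-Diels–Alder reaction. The closest known reaction types are the phosphoric acid-catalysed enantioselective [4+2] cycloaddition of ortho-quinone methides generated from ortho-hydroxybenzylic alcohols with styrenes and the racemic acid-catalysed union of salicylaldehydes, orthoformates and alkenes to 4-alkoxychromans; their combination, an enantioselective cycloaddition of a 4-alkoxy methide, is untested. Ring C is closed in the cycloaddition mode, four atoms (O1, C8a, C4a, C4) coming from the methide and two (C3, C2) from the styrene, with C–C bonding ahead of C–O bonding. C4 is set by the face of the E-methide that the 3,3'-aryl groups of the phosphate leave open and C2 by the endo approach of the anisyl group, which gives the 2,4-cis (2S,4S) adduct, so both centres descend from the catalyst. Regiochemistry follows polarity, and chemoselectivity over the prenyl alkenes should be secured by the far higher nucleophilicity of the excess 4-methoxystyrene, by the absence of a prenyl group ortho to the formyl carbon (no intramolecular Prins closure) and by an acid too weak to add the phenol across its neighbouring prenyl group or to re-ionise the product, which lacks the assisting hydroxyl. Only C2 survives to the target, so the selectivity that matters is the enantiomeric purity at C2, which requires high endo selectivity as well as high methide-face selectivity.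

Step 5
Reactants: 12 cycloadduct ((2S,4S)-4-methoxy-2-(4-methoxyphenyl)-6,8-bis(3-methylbut-2-enyl)-7-(triisopropylsilyloxy)chromane)
Product: 13 flavan-4-ol ((2S)-2-(4-methoxyphenyl)-6,8-bis(3-methylbut-2-enyl)-7-(triisopropylsilyloxy)chroman-4-ol as a mixture of C4 epimers)
Conditions: 0.1 M aq. HCl, THF (1:3), 0 °C to rt
Reagents that add atoms: water, O
Why: SN1 solvolysis of an acetal-like benzylic ether, in which the C4–OMe bond is ortho to the ring oxygen and para to the silyloxy group and should therefore ionise under acid too mild to affect the prenyl groups, the silyl ether or the C2–O1 bond, water trapping the cation and the C4 epimer ratio being irrelevant.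

Step 6
Reactants: 13 flavan-4-ol ((2S)-2-(4-methoxyphenyl)-6,8-bis(3-methylbut-2-enyl)-7-(triisopropylsilyloxy)chroman-4-ol as a mixture of C4 epimers)
Product: 14 silyl flavanone ((2S)-2-(4-methoxyphenyl)-6,8-bis(3-methylbut-2-enyl)-7-(triisopropylsilyloxy)chroman-4-one)
Conditions: Dess–Martin periodinane (1.3 equiv), NaHCO3 (3 equiv), CH2Cl2, 0 °C to rt
Reagents that add atoms: none
Why: Dess–Martin oxidation of a secondary benzylic alcohol under bicarbonate buffering should converge both C4 epimers on the ketone without touching the trisubstituted alkenes, the aryl silyl ether or the C2 stereocentre.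

Step 7
Reactants: 14 silyl flavanone ((2S)-2-(4-methoxyphenyl)-6,8-bis(3-methylbut-2-enyl)-7-(triisopropylsilyloxy)chroman-4-one)
Product: 15 target flavanone ((2S)-7-hydroxy-2-(4-methoxyphenyl)-6,8-bis(3-methylbut-2-enyl)chroman-4-one)
Conditions: Bu4NF (1.2 equiv), AcOH (1.5 equiv), THF, 0 °C
Reagents that add atoms: none
Why: Fluoride-mediated desilylation, in which the aryl O–Si bond para to the new ketone behaves as a vinylogous silyl ester and should be cleaved by acetic acid-buffered fluoride, the buffer keeping the medium non-basic so that ring C cannot open to the chalcone by retro-oxa-Michael elimination and C2 stays S.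

Compound list
1 | 2,4-dihydroxybenzaldehyde (β-resorcylaldehyde) | O=Cc1ccc(O)cc1O | starting material
2 | 2,4-dihydroxy-5-iodobenzaldehyde (principal monoiodide, not isolated) | O=Cc1cc(I)c(O)cc1O | intermediate
3 | 2,4-dihydroxy-3,5-diiodobenzaldehyde | O=Cc1cc(I)c(O)c(I)c1O | intermediate
4 | 2-hydroxy-3,5-diiodo-4-(triisopropylsilyloxy)benzaldehyde | O=Cc1cc(I)c(O[Si](C(C)C)(C(C)C)C(C)C)c(I)c1O | intermediate
5 | tributyl(3-methylbut-2-enyl)stannane | CC(C)=CC[Sn](CCCC)(CCCC)CCCC | starting material
6 | 2-hydroxy-3-iodo-5-(3-methylbut-2-enyl)-4-(triisopropylsilyloxy)benzaldehyde (not isolated) | O=Cc1cc(CC=C(C)C)c(O[Si](C(C)C)(C(C)C)C(C)C)c(I)c1O | intermediate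
7 | 2-hydroxy-3,5-bis(3-methylbut-2-enyl)-4-(triisopropylsilyloxy)benzaldehyde | O=Cc1cc(CC=C(C)C)c(O[Si](C(C)C)(C(C)C)C(C)C)c(CC=C(C)C)c1O | intermediate
8 | trimethyl orthoformate | COC(OC)OC | starting material
9 | 4-methoxystyrene (1-ethenyl-4-methoxybenzene) | C=Cc1ccc(OC)cc1 | starting material
10 | 6-(dimethoxymethyl)-2,4-bis(3-methylbut-2-enyl)-3-(triisopropylsilyloxy)phenol (not isolated) | COC(OC)c1cc(CC=C(C)C)c(O[Si](C(C)C)(C(C)C)C(C)C)c(CC=C(C)C)c1O | intermediate
11 | (6E)-6-(methoxymethylidene)-2,4-bis(3-methylbut-2-enyl)-3-(triisopropylsilyloxy)cyclohexa-2,4-dien-1-one (not isolated) | CO/C=C1\C=C(CC=C(C)C)C(O[Si](C(C)C)(C(C)C)C(C)C)=C(CC=C(C)C)C1=O | intermediate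
12 | (2S,4S)-4-methoxy-2-(4-methoxyphenyl)-6,8-bis(3-methylbut-2-enyl)-7-(triisopropylsilyloxy)chromane | COc1ccc([C@@H]2C[C@H](OC)c3cc(CC=C(C)C)c(O[Si](C(C)C)(C(C)C)C(C)C)c(CC=C(C)C)c3O2)cc1 | intermediate
13 | (2S)-2-(4-methoxyphenyl)-6,8-bis(3-methylbut-2-enyl)-7-(triisopropylsilyloxy)chroman-4-ol, mixture of C4 epimers | COc1ccc([C@@H]2CC(O)c3cc(CC=C(C)C)c(O[Si](C(C)C)(C(C)C)C(C)C)c(CC=C(C)C)c3O2)cc1 | intermediate
14 | (2S)-2-(4-methoxyphenyl)-6,8-bis(3-methylbut-2-enyl)-7-(triisopropylsilyloxy)chroman-4-one | COc1ccc([C@@H]2CC(=O)c3cc(CC=C(C)C)c(O[Si](C(C)C)(C(C)C)C(C)C)c(CC=C(C)C)c3O2)cc1 | intermediate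
15 | (2S)-7-hydroxy-2-(4-methoxyphenyl)-6,8-bis(3-methylbut-2-enyl)chroman-4-one, the target flavanone | COc1ccc([C@@H]2CC(=O)c3cc(CC=C(C)C)c(O)c(CC=C(C)C)c3O2)cc1 | target

Total step count: 7
Longest linear sequence: 7 steps (1 to 15)

Steps most likely to fail

Step 4. The phosphate may discriminate poorly between the two faces of the methide, giving low enantiomeric purity at C2. Other failure processes are acid-triggered addition of the phenol to its neighbouring prenyl group, cationic oligomerisation of the styrene, and erosion of configuration through reversible opening of the C2–O1 bond. The fallback uses known chemistry only, sets out from 7 and comes back at 14. Addition of HC≡CMgBr (3 equiv, THF, 0 °C) to the aldehyde should give the racemic propargylic alcohol F1. MnO2 (CH2Cl2, rt) should oxidise it to the ynone F2. Diethylamine (CH2Cl2, rt) should add in conjugate fashion to give the enaminone F3, which is not isolated and should close with loss of the amine on contact with silica gel to the chromone F4. Enantioselective conjugate addition of 4-methoxyphenylboronic acid to the chromone should then give 14 directly, so steps 5 and 6 are not needed. Its conditions are Pd(OCOCF3)2 (divalent palladium), 4-tert-butyl-2-(pyridin-2-yl)-4,5-dihydrooxazole in the antipode that gives 2S, NH4PF6, H2O, 1,2-dichloroethane, 60 °C.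

Step 3. Allylic transposition during transfer of the prenyl group may give 1,1-dimethylallyl isomers. The second coupling at the hindered position between the hydroxyl and the silyloxy group may stall, and the acidic phenol may protodestannylate the reagent. The fallback sets out from 4 and comes back at 7. Twofold Stille coupling with allyltributylstannane (Pd(PPh3)4, DMF, 90 °C), which has no regiochemical ambiguity and a smaller transferring group, should pass through the monoallyl iodide F5 (not isolated) to the diallyl aldehyde F6. Cross-metathesis with 2-methyl-2-butene (second-generation Grubbs catalyst, CH2Cl2/2-methyl-2-butene, 40 °C) should then convert both allyl groups into prenyl groups, passing through the allyl prenyl aldehyde F7 (not isolated), and give 7.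

Step 7. Fluoride or the liberated phenoxide may open ring C by retro-oxa-Michael elimination to the 2'-hydroxychalcone, which recloses without stereocontrol and erodes C2. Alternatively, the doubly flanked silyl ether may cleave so slowly that harsher conditions are forced. The fallback changes the order of events, sets out from 13 and comes back at 15. Desilylation with Bu4NF (THF, 0 °C) before the carbonyl exists, when ring C cannot open, should give the phenolic diol F8. Activated MnO2 (CH2Cl2, rt) should then oxidise the para-hydroxybenzylic alcohol selectively in the presence of the free phenol and the prenyl groups to give 15.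

Further compounds
F1 | step 4 | 1-[2-hydroxy-3,5-bis(3-methylbut-2-enyl)-4-(triisopropylsilyloxy)phenyl]prop-2-yn-1-ol (racemic) | C#CC(O)c1cc(CC=C(C)C)c(O[Si](C(C)C)(C(C)C)C(C)C)c(CC=C(C)C)c1O
F2 | step 4 | 1-[2-hydroxy-3,5-bis(3-methylbut-2-enyl)-4-(triisopropylsilyloxy)phenyl]prop-2-yn-1-one | C#CC(=O)c1cc(CC=C(C)C)c(O[Si](C(C)C)(C(C)C)C(C)C)c(CC=C(C)C)c1O
F3 | step 4 | (E)-3-(diethylamino)-1-[2-hydroxy-3,5-bis(3-methylbut-2-enyl)-4-(triisopropylsilyloxy)phenyl]prop-2-en-1-one | CCN(CC)/C=C/C(=O)c1cc(CC=C(C)C)c(O[Si](C(C)C)(C(C)C)C(C)C)c(CC=C(C)C)c1O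
F4 | step 4 | 6,8-bis(3-methylbut-2-enyl)-7-(triisopropylsilyloxy)-4H-chromen-4-one | O=c1ccoc2c(CC=C(C)C)c(O[Si](C(C)C)(C(C)C)C(C)C)c(CC=C(C)C)cc12
F5 | step 3 | 2-hydroxy-3-iodo-5-(prop-2-enyl)-4-(triisopropylsilyloxy)benzaldehyde | O=Cc1cc(CC=C)c(O[Si](C(C)C)(C(C)C)C(C)C)c(I)c1O
F6 | step 3 | 2-hydroxy-3,5-di(prop-2-enyl)-4-(triisopropylsilyloxy)benzaldehyde | O=Cc1cc(CC=C)c(O[Si](C(C)C)(C(C)C)C(C)C)c(CC=C)c1O
F7 | step 3 | 2-hydroxy-5-(3-methylbut-2-enyl)-3-(prop-2-enyl)-4-(triisopropylsilyloxy)benzaldehyde | O=Cc1cc(CC=C(C)C)c(O[Si](C(C)C)(C(C)C)C(C)C)c(CC=C)c1O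
F8 | step 7 | (2S)-2-(4-methoxyphenyl)-6,8-bis(3-methylbut-2-enyl)chromane-4,7-diol, mixture of C4 epimers | COc1ccc([C@@H]2CC(O)c3cc(CC=C(C)C)c(O)c(CC=C(C)C)c3O2)cc1
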